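**Assumption:** "Isobutylshikonin" is taken as the isobutyrate (2-methylpropanoate) ester of (R)-shikonin, exactly as the SMILES shows; the single stereocentre is (R).

## Retrosynthetic overview

1. Target 12 ⇒ Diels–Alder/ring-opening/aromatisation of the chiral benzoquinone 8 with 2,5-bis(trimethylsilyloxy)furan 11. The furan is dearomatised and becomes the 5,8-dihydroxy ring, so the naphthazarin appears unprotected in the last step.
2. Quinone 8 ⇒ CAN oxidative dearomatisation of the dimethoxyarene ester 7.
3. 7 ⇒ isobutyrylation of 5 ⇒ cross-metathesis of 3 with 2-methyl-2-butene ⇒ Brown allylation of 2,5-dimethoxybenzaldehyde 1, which sets (R).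
4. 11 ⇒ succinic anhydride 9 by double enol silylation.
5. Ring order: the benzene ring of 1 becomes the quinone ring; the dihydroxy-benzenoid ring is formed last.

## Route

**Step 1**
Reactants: 1 (2,5-dimethoxybenzaldehyde); 2 (allylmagnesium bromide)
Product: 3, (R)-1-(2,5-dimethoxyphenyl)but-3-en-1-ol
Conditions: (+)-Ipc2BOMe [(−)-α-pinene series], allylMgBr, Et2O, 0 °C → rt, filter Mg salts; then 1, Et2O/pentane, −100 °C; NaOH, 30% H2O2, rt
Reagents that add atoms: allylmagnesium bromide (2), C=CC[Mg]Br
Why: Brown asymmetric allylboration through a closed chair transition state. The (+)-α-pinene-derived reagent gives (S)-1-arylbut-3-en-1-ols, so the (−)-α-pinene-derived (+)-Ipc2B(allyl) adds to the Re face and gives the (R)-carbinol (expected ≥95% ee under salt-free, −100 °C conditions).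

**Step 2**
Reactants: 3; 4 (2-methyl-2-butene)
Product: 5, (R)-1-(2,5-dimethoxyphenyl)-4-methylpent-3-en-1-ol
Conditions: Grubbs II (3 mol%), 2-methyl-2-butene (large excess, co-solvent), CH2Cl2, rt → 40 °C (sealed), 12 h
Reagents that add atoms: 2-methyl-2-butene (4), CC=C(C)C
Why: Olefin cross-metathesis of a terminal alkene with excess 2-methyl-2-butene caps it as the isopropylidene (prenyl-type) olefin with loss of propene; the carbinol centre is not involved.

**Step 3**
Reactants: 5; 6 (isobutyryl chloride)
Product: 7, (R)-1-(2,5-dimethoxyphenyl)-4-methylpent-3-en-1-yl 2-methylpropanoate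
Conditions: i-PrCOCl (1.3 equiv), Et3N, DMAP (10 mol%), CH2Cl2, 0 °C → rt
Reagents that add atoms: isobutyryl chloride (6), CC(C)C(=O)Cl
Why: DMAP-catalysed O-acylation occurs at oxygen, so the C–O stereocentre is retained; the ester also protects the benzylic alcohol for the oxidation.

**Step 4**
Reactants: 7
Product: 8, (1R)-1-(3,6-dioxocyclohexa-1,4-dien-1-yl)-4-methylpent-3-en-1-yl 2-methylpropanoate (2-substituted 1,4-benzoquinone)
Conditions: CAN (2.5 equiv), MeCN/H2O (2:1), 0 °C, 15 min
Reagents that add atoms: water, O (supplies the quinone oxygens; both OMe leave as MeOH)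
Why: Oxidative demethylation/dearomatisation of a p-dimethoxyarene via the arene radical cation is fast at 0 °C; the ester, the trisubstituted alkene and the benzylic C–O bond survive, as in the analogous oxidations of shikonin-type tetramethoxynaphthalene esters.

**Step 5**
Reactants: 9 (succinic anhydride); 10 (chlorotrimethylsilane)
Product: 11, 2,5-bis(trimethylsilyloxy)furan
Conditions: TMSCl (2.4 equiv), Et3N (2.4 equiv), ZnCl2 (cat.), MeCN, rt → 50 °C; filter, distil under reduced pressure, store under Ar
Reagents that add atoms: chlorotrimethylsilane (10), C[Si](C)(C)Cl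
Why: Double enol silylation of the cyclic anhydride gives the aromatic, electron-rich 2,5-dioxygenated furan (a bis-silyl ketene acetal).

**Step 6**
Reactants: 8; 11
Product: 12, isobutyrylshikonin, (1R)-1-(5,8-dihydroxy-1,4-dioxo-1,4-dihydronaphthalen-2-yl)-4-methylpent-3-en-1-yl 2-methylpropanoate
Conditions: 11 (1.2 equiv), CH2Cl2, −78 °C → rt, Ar, dark; then 1 M HCl/THF, rt, 30 min; SiO2 chromatography in the dark
Reagents that add atoms: none (aqueous acid supplies only H; the TMS groups and one furan oxygen leave as TMSOH/(TMS)2O)
Why: Diels–Alder addition of a 2,5-bis(silyloxy)furan to a quinone, followed by oxa-bridge opening and enolisation, is an established way to fuse a dihydroxybenzene ring onto a quinone (p-benzoquinone gives naphthazarin); its use on this chiral monosubstituted quinone is an untested extension. The symmetric diene should add to the unhindered C5=C6 bond of 8. The adduct is a 4a,8a-dihydro-1,4,5,8-tetraone already at the naphthazarin oxidation level, so it tautomerises to 12 without an oxidant. The stereocentre is not touched.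

## Compound list

1 | 2,5-dimethoxybenzaldehyde | COc1ccc(OC)c(C=O)c1 | starting material
2 | allylmagnesium bromide | C=CC[Mg]Br | starting material
3 | (R)-1-(2,5-dimethoxyphenyl)but-3-en-1-ol | C=CC[C@@H](O)c1cc(OC)ccc1OC | intermediate
4 | 2-methyl-2-butene | CC=C(C)C | starting material
5 | (R)-1-(2,5-dimethoxyphenyl)-4-methylpent-3-en-1-ol | CC(C)=CC[C@@H](O)c1cc(OC)ccc1OC | intermediate
6 | isobutyryl chloride | CC(C)C(=O)Cl | starting material
7 | (R)-1-(2,5-dimethoxyphenyl)-4-methylpent-3-en-1-yl 2-methylpropanoate | CC(C)=CC[C@@H](OC(=O)C(C)C)c1cc(OC)ccc1OC | intermediate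
8 | (1R)-1-(3,6-dioxocyclohexa-1,4-dien-1-yl)-4-methylpent-3-en-1-yl 2-methylpropanoate | CC(C)=CC[C@@H](OC(=O)C(C)C)C1=CC(=O)C=CC1=O | intermediate
9 | succinic anhydride | O=C1CCC(=O)O1 | starting material
10 | chlorotrimethylsilane | C[Si](C)(C)Cl | starting material
11 | 2,5-bis(trimethylsilyloxy)furan | C[Si](C)(C)Oc1ccc(O[Si](C)(C)C)o1 | intermediate
12 | isobutyrylshikonin | CC(C)=CC[C@@H](OC(=O)C(C)C)C1=CC(=O)c2c(O)ccc(O)c2C1=O | target

## Summary

**Total steps:** 6. **Longest linear sequence:** 5 (1 → 3 → 5 → 7 → 8 → 12); step 5 is a one-step side branch.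

**Steps most likely to fail, with fallbacks**

1. **Step 6 (furan Diels–Alder/aromatisation).** Risks: electron transfer from the very electron-rich furan to the quinone; Mukaiyama–Michael addition followed by premature aromatisation to an aryl-succinic anhydride; attack at the substituted C=C. Fallback: invert the order of events. Make the parent naphthazarin first (p-benzoquinone + 11), convert it to 1,4,5,8-tetramethoxynaphthalene, formylate, run the same allylation/cross-metathesis/acylation on that aldehyde, and unmask by CAN then AgO/HNO3.

2. **Step 4 (CAN oxidation).** Risks: biaryl diquinone formation, or acid solvolysis (and racemisation) of the electron-rich benzylic ester. Fallback: change the phenol masking. Start from 5-methoxysalicylaldehyde with the phenol as a TBS ether, run the same steps, then remove TBS and oxidise the resulting p-methoxyphenol to the quinone with PhI(OAc)2 in aqueous MeCN under near-neutral conditions.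

3. **Step 2 (cross-metathesis).** Risks: incomplete conversion or ethylidene (crotyl) by-product. Fallback: form the C–C bond and stereocentre differently. ortho-Lithiate 1,4-dimethoxybenzene (n-BuLi/TMEDA), acylate with N-methoxy-N-methyl-4-methylpent-3-enamide, and reduce the ketone with (+)-DIP-Cl to give 5 directly with the prenyl unit already in place.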